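Remark on the chemistry (assumption): 13 and 14 are written as the 3,4-trans (3S,4R) isomers expected from the ring closure, although either C4 epimer would serve because C4 becomes the carbonyl carbon; the sense of induction of the chiral acid cannot be predicted for this ion pair, so the catalyst antipode that leads to (3S) is to be chosen by testing both.

## Structural features

The target is an isoflavanone: benzo ring A is fused to dihydropyranone ring C (O1, C2, C3, C4, C4a, C8a), and aryl ring B sits on C3. Ring A carries a free hydroxyl at C7, para to C4a and meta to O1. Ring B carries a 2'-hydroxyl, a 4'-methoxy group and a 5'-(3-methylbut-2-enyl) chain. C3 is the only stereocentre, (S)-configured, with no neighbouring stereocentre to relay from. Because C3 is benzylic and α to the C4 ketone, it epimerises through the enol under base, so setting and keeping this centre is the real difficulty, not the connectivity. The prenyl alkene excludes hydrogenolysis, strong protic acid and electrophilic oxidants, and the 2'-oxygen, five atoms from C4, can add to an electrophilic C4 if left unhindered. The key step uses the fact that ring C is a three-carbon bridge (C2–C3–C4) between O1 and C4a of a resorcinol-type ring. O1–C2 can be an aryloxymethyl cation, C3=C4 the enol ether of the ring B arylacetaldehyde, and C4a, para to the C7 oxygen, the arene nucleophile that closes the ring.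

## Logic of the disconnections

16 to 15. The two aryl O–Si bonds (at O7 and O2') are cut last. Bulky silyl ethers survive the cationic and oxidative steps and come off without hydrogen, strong acid or strong base. The skeleton is unchanged, but 15 has no acidic OH. The forward step must use fluoride buffered well enough that C3 is not enolised.

15 to 14 to 13. No skeletal bond is cut; C4=O is taken back to C4–OH and then to C4–O–SiMe3. The reason is that the annulation delivers C4 at the alcohol level. The gain is that C3 carries no acidic hydrogen in 13 and 14, so the stereocentre is safe until the penultimate step, and the C4 configuration does not matter. The forward steps must cleave the alkyl silyl ether without touching the two aryl silyl ethers and must oxidise without base.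

13 to 4 plus 12. C2–C3 and C4–C4a are cut. The polarity is consonant throughout: C2 is a formaldehyde-level electrophile, C3 an enol carbon, C4 an aldehyde-level electrophile and C4a an electron-rich arene carbon. Ring C and the stereocentre then arise in one convergent step from two fragments of similar size, one of them achiral and two steps from 1. The forward step needs a chiral counter-anion that controls the face of 12, closure para to the ring A silyloxy group, and a cation that prefers the enol silane to the prenyl alkene. Triisopropylsilyl groups on both phenols are kept for this reason, and 4 is the partner used in excess.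

12 to 11 to 9. The enol O–Si bond is cut, then the C3–C4 bond between the benzylic carbon and the homologating carbon (10 is the in-flask link). This returns the two-carbon unit to a benzaldehyde and uses a standard one-carbon homologation. The forward steps must give the Z enol silane and must hydrolyse an enol ether without harming the prenyl group or the aryl silyl ether.

9 to 7 plus 8, then 7 to 6 to 5. The aryl–CH2 bond of the prenyl group is cut, then the O–Si bond, then the C5–Br bond. The prenyl group sits para to the hydroxyl and ortho to the methoxy group of 5, exactly where electrophilic bromination goes. The forward coupling must transfer the prenyl group through its CH2 terminus and tolerate the aldehyde.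

4 to 2 plus 3, then 2 to 1. The O1–C2 bond is cut, then one O–Si bond. This gives a symmetrical diol and a commercial halomethyl ester. The forward steps need mono-silylation (excess 1) and O-alkylation in preference to acyl transfer.

## Other disconnections considered

Alternative 1: The cut removes C3, with ring B attached, from between C2 and C4, leaving a benzofuranone. In the forward step the arylchlorocarbene from 3-aryl-3-chlorodiazirine A1 would cyclopropanate 6-(methoxymethoxy)-3-(trimethylsilyloxy)benzofuran A2. The halocyclopropane would open with loss of chloride and silyl to the ring-expanded isoflavone A3.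
- In favour: one-carbon ring expansions of this kind have closer precedent than step 8, and on that point the alternative is the better plan. A3 is a flat, robust compound, easier to handle than the acid-labile 13.
- Against: A3 is achiral, so C3 must be set afterwards by an asymmetric reduction of the C2=C3 bond, probably through the alcohol and back. The carbene would add to a prenyl alkene, so a bromide placeholder and a late Stille coupling are needed. The methoxymethyl groups need acid for removal, on an enolisable ketone that carries a prenyl group. The diazirine is an energetic compound.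
- Comparison: structurally both plans join two aryl fragments in one step. Mechanistically the alternative is on firmer ground for ring formation but leaves the stereocentre unsolved. In step economy it is worse, with four or more steps after A3 against three after 13. Both plans are equal in needing a redox adjustment at C4.

Alternative 2: The cut is C3–C4. Aldehyde A4, with ring A carrying the formyl group and a benzylic sulfone on the O1–C2–C3 tether, would lose sulfinate under base to give an ortho-quinone methide on ring B. A chiral triazolium-derived carbene would convert the aldehyde into a Breslow intermediate that adds to C3, giving isoflavanone A5.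
- In favour: C4 arrives at the ketone level and the 2'-hydroxyl is already free, so one deprotection reaches the target. This endgame is better than the three steps after 13. Intramolecular Stetter closures to chromanones are an established class, and no acid comes near the prenyl group.
- Against: the base that generates the carbene and the quinone methide acts on a product whose C3 is readily enolised. The quinone methide carries a β-aryloxy group that can be expelled, and its geometry is not fixed, so facial control is uncertain. A4 needs a longer, linear assembly of the O1–C2–C3 tether.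
- Comparison: the two plans are equal in closing ring C and setting C3 in one catalytic step, and neither key step has direct precedent. The alternative is better after the key step and worse before it and in product stability under its own conditions.

Alternative 3: The cut is O1–C2. α-Aryl enone A6 would cyclise under a chiral phosphoric acid by 6-endo-trig addition of the ring A phenol to the terminal CH2. The enol would then be protonated at C3 to give isoflavanone A7.
- In favour: A6 comes from a deoxybenzoin by methylenation, the step is an isomerisation with no by-product, and C4 is at the right oxidation level. In step count and reagent simplicity the alternative is the better plan.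
- Against: the stereocentre would be set by proton transfer at the very position that makes the product labile, so the catalyst can also racemise A7. The uncatalysed cyclisation of such hydroxyaryl enones is fast and would give a racemic background. A6 is prone to spontaneous closure and polymerisation. The final acid deprotection is the same hazard as in alternative 1.
- Comparison: structurally the simplification is equal (two aryl fragments). Mechanistically the chosen plan sets C3 in an irreversible C–C bond formation and keeps it non-acidic for two more steps, which is the stronger position. The alternative is better on length.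

Key step: step 8

## Route

Step 1
Reactants: 1 resorcinol
Product: 2 3-(triisopropylsilyloxy)phenol
Conditions: TIPSCl (1 equiv), 1 (3 equiv), imidazole, DMF, 0 °C to rt
Reagents that add atoms: triisopropylsilyl chloride, CC(C)[Si](Cl)(C(C)C)C(C)C
Why: Phenol silylation with a silyl chloride and imidazole; the excess of the cheap, water-soluble diol suppresses bis-silylation and is washed out.

Step 2
Reactants: 2 3-(triisopropylsilyloxy)phenol; 3 bromomethyl acetate
Product: 4 [3-(triisopropylsilyloxy)phenoxy]methyl acetate
Conditions: iPr2NEt, DMF, 0 °C to rt
Reagents that add atoms: none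
Why: O-alkylation (SN2) of the phenol by the very reactive α-acyloxy bromide, the usual way to aryl acetoxymethyl ethers; the hindered amine keeps free phenoxide low, which limits acyl transfer and leaves the aryl silyl ether alone.

Step 3
Reactants: 5 2-hydroxy-4-methoxybenzaldehyde
Product: 6 5-bromo-2-hydroxy-4-methoxybenzaldehyde
Conditions: NBS, MeCN, 0 °C to rt
Reagents that add atoms: N-bromosuccinimide, O=C1CCC(=O)N1Br
Why: Electrophilic aromatic bromination; C5 is para to the hydroxyl and ortho to the methoxy group and is less hindered than C3, which lies between the two oxygens.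

Step 4
Reactants: 6 5-bromo-2-hydroxy-4-methoxybenzaldehyde
Product: 7 5-bromo-4-methoxy-2-(triisopropylsilyloxy)benzaldehyde
Conditions: TIPSCl, imidazole, DMF, rt
Reagents that add atoms: triisopropylsilyl chloride, CC(C)[Si](Cl)(C(C)C)C(C)C
Why: Phenol silylation; the bulky ether later prevents benzofuran formation from the arylacetaldehyde and keeps the 2'-oxygen out of the key step.

Step 5
Reactants: 7 5-bromo-4-methoxy-2-(triisopropylsilyloxy)benzaldehyde; 8 tributyl(3-methylbut-2-en-1-yl)stannane
Product: 9 4-methoxy-5-(3-methylbut-2-en-1-yl)-2-(triisopropylsilyloxy)benzaldehyde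
Conditions: Pd(PPh3)4 (5 mol %), DMF, 90 °C
Reagents that add atoms: none
Why: Stille coupling; after oxidative addition of zerovalent palladium to the aryl bromide, the prenyl group is expected to transfer through its unsubstituted CH2 terminus, and the fluoride-free conditions spare the aryl silyl ether and the aldehyde.

Step 6
Reactants: 9 4-methoxy-5-(3-methylbut-2-en-1-yl)-2-(triisopropylsilyloxy)benzaldehyde
Product: 11 [4-methoxy-5-(3-methylbut-2-en-1-yl)-2-(triisopropylsilyloxy)phenyl]acetaldehyde, via methyl enol ether 10 (not isolated)
Conditions: Ph3P(CH2OMe)Cl, KOt-Bu, THF, 0 °C to rt; then 2 M HCl (aq), rt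
Reagents that add atoms: (methoxymethyl)triphenylphosphonium chloride, COC[P+](c1ccccc1)(c1ccccc1)c1ccccc1.[Cl-]; water, O
Why: Wittig methoxymethylenation gives the β-methoxystyrene (either geometry serves), and dilute acid hydrolyses this enol ether, which is protonated far more easily than the prenyl alkene, to the homologous aldehyde; the aryl triisopropylsilyl ether resists dilute acid.

Step 7
Reactants: 11 [4-methoxy-5-(3-methylbut-2-en-1-yl)-2-(triisopropylsilyloxy)phenyl]acetaldehyde
Product: 12 (Z)-1-[4-methoxy-5-(3-methylbut-2-en-1-yl)-2-(triisopropylsilyloxy)phenyl]-2-(trimethylsilyloxy)ethene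
Conditions: TMSOTf, Et3N, Et2O, 0 °C; pentane, filtration under argon, used without chromatography
Reagents that add atoms: trimethylsilyl trifluoromethanesulfonate, C[Si](C)(C)OS(=O)(=O)C(F)(F)F
Why: Soft enolisation: O-silylation of the aldehyde followed by amine deprotonation of the benzylic α-position; the Z isomer is expected to dominate because the reacting conformer keeps the α-aryl group eclipsed with the C=O bond, and the geometry is to be checked before use.

Step 8
Reactants: 4 [3-(triisopropylsilyloxy)phenoxy]methyl acetate; 12 (Z)-1-[4-methoxy-5-(3-methylbut-2-en-1-yl)-2-(triisopropylsilyloxy)phenyl]-2-(trimethylsilyloxy)ethene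
Product: 13 (3S,4R)-3-[4-methoxy-5-(3-methylbut-2-en-1-yl)-2-(triisopropylsilyloxy)phenyl]-7-(triisopropylsilyloxy)-4-(trimethylsilyloxy)chroman
Conditions: chiral IDPi acid [(3,3'-Ar2-BINOL)P(=NSO2CF3)]2NH (Ar = 3,5-(CF3)2C6H3, 5 mol %), PhMe, −60 °C, 4 (1.3 equiv) added slowly; Et3N quench at −60 °C
Reagents that add atoms: none
Why: Proposed new method: the confined strong acid protonates the acetal-type acetate of 4, acetic acid leaves, and the aryloxymethyl oxocarbenium ion stays paired with the chiral imidodiphosphorimidate anion; the aryl-bearing carbon of 12 attacks its CH2 terminus in a Mukaiyama-type addition (C2–C3), the trimethylsilyloxocarbenium ion so formed at C4 is trapped by the ring A carbon ortho to O1 and para to the silyloxy group (C4–C4a), and the arenium ion returns the proton to the anion. The closest known reaction types are the oxa-Povarov annulation of aryloxymethyl cations with alkenes, which gives racemic chromans, and additions of silyl enolates to formaldehyde-derived cations held by confined chiral anions; an aldehyde enol silane as the two-carbon partner under anion control has not been shown. Ring C closes by a 6-exo-trig Friedel–Crafts attack on the exocyclic C=O+ bond, the second bond of a stepwise cationic [4+2] annulation. C3 is set in the first bond formation by the chiral anion, which has to tell apart the two faces of the geometrically pure Z enol silane; C4 follows from C3 in the closure, where the C3 aryl and C4 silyloxy groups should both sit pseudo-equatorial (3,4-trans), and it is erased in step 10. The step needs ionisation of 4 to outrun C-protonation of 12, attack by the enol silane in preference to the prenyl alkene or an arene, and closure para instead of ortho to the ring A silyloxy group. Low temperature, slow addition of 4, the far higher nucleophilicity of the enol silane, and the bulk of the triisopropylsilyl groups, which shield the position between the ring A oxygens and keep the 2'-oxygen away from C4, are meant to secure these.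

Step 9
Reactants: 13 (3S,4R)-3-[4-methoxy-5-(3-methylbut-2-en-1-yl)-2-(triisopropylsilyloxy)phenyl]-7-(triisopropylsilyloxy)-4-(trimethylsilyloxy)chroman
Product: 14 (3S,4R)-3-[4-methoxy-5-(3-methylbut-2-en-1-yl)-2-(triisopropylsilyloxy)phenyl]-7-(triisopropylsilyloxy)chroman-4-ol
Conditions: K2CO3 (0.2 equiv), MeOH/THF, 0 °C, short reaction time
Reagents that add atoms: none
Why: Methanolysis of the trimethylsilyl alkyl ether, which should be cleaved much faster than the hindered aryl triisopropylsilyl ethers under brief, cold, catalytic base; no epimerisable centre is present at this stage.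

Step 10
Reactants: 14 (3S,4R)-3-[4-methoxy-5-(3-methylbut-2-en-1-yl)-2-(triisopropylsilyloxy)phenyl]-7-(triisopropylsilyloxy)chroman-4-ol
Product: 15 (3S)-3-[4-methoxy-5-(3-methylbut-2-en-1-yl)-2-(triisopropylsilyloxy)phenyl]-7-(triisopropylsilyloxy)chroman-4-one
Conditions: Dess–Martin periodinane, CH2Cl2, 0 °C to rt
Reagents that add atoms: none
Why: Dess–Martin oxidation of the secondary benzylic alcohol under neutral to weakly acidic conditions, which spare the prenyl group and the aryl silyl ethers and should not enolise the new α-aryl ketone; C3 is retained while C4 ceases to be a stereocentre.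

Step 11
Reactants: 15 (3S)-3-[4-methoxy-5-(3-methylbut-2-en-1-yl)-2-(triisopropylsilyloxy)phenyl]-7-(triisopropylsilyloxy)chroman-4-one
Product: 16 (3S)-7-hydroxy-3-[2-hydroxy-4-methoxy-5-(3-methylbut-2-en-1-yl)phenyl]chroman-4-one
Conditions: TBAF, AcOH (1:1.5), THF, 0 °C
Reagents that add atoms: none
Why: Fluoride cleaves both aryl silyl ethers; the acetic acid buffer protonates the phenoxides as they form and keeps the medium too weakly basic to enolise C3.

## Compound list

1 | resorcinol (benzene-1,3-diol) | Oc1cccc(O)c1 | starting material
2 | 3-(triisopropylsilyloxy)phenol | Oc1cccc(O[Si](C(C)C)(C(C)C)C(C)C)c1 | intermediate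
3 | bromomethyl acetate | CC(=O)OCBr | starting material
4 | [3-(triisopropylsilyloxy)phenoxy]methyl acetate | CC(=O)OCOc1cccc(O[Si](C(C)C)(C(C)C)C(C)C)c1 | intermediate
5 | 2-hydroxy-4-methoxybenzaldehyde | COc1ccc(C=O)c(O)c1 | starting material
6 | 5-bromo-2-hydroxy-4-methoxybenzaldehyde | COc1cc(O)c(C=O)cc1Br | intermediate
7 | 5-bromo-4-methoxy-2-(triisopropylsilyloxy)benzaldehyde | COc1cc(O[Si](C(C)C)(C(C)C)C(C)C)c(C=O)cc1Br | intermediate
8 | tributyl(3-methylbut-2-en-1-yl)stannane | CCCC[Sn](CCCC)(CCCC)CC=C(C)C | starting material
9 | 4-methoxy-5-(3-methylbut-2-en-1-yl)-2-(triisopropylsilyloxy)benzaldehyde | COc1cc(O[Si](C(C)C)(C(C)C)C(C)C)c(C=O)cc1CC=C(C)C | intermediate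
10 | 1-methoxy-2-[4-methoxy-5-(3-methylbut-2-en-1-yl)-2-(triisopropylsilyloxy)phenyl]ethene, E/Z mixture, not isolated | COC=Cc1cc(CC=C(C)C)c(OC)cc1O[Si](C(C)C)(C(C)C)C(C)C | intermediate
11 | [4-methoxy-5-(3-methylbut-2-en-1-yl)-2-(triisopropylsilyloxy)phenyl]acetaldehyde | O=CCc1cc(CC=C(C)C)c(OC)cc1O[Si](C(C)C)(C(C)C)C(C)C | intermediate
12 | (Z)-1-[4-methoxy-5-(3-methylbut-2-en-1-yl)-2-(triisopropylsilyloxy)phenyl]-2-(trimethylsilyloxy)ethene | C[Si](C)(C)O/C=C\c1cc(CC=C(C)C)c(OC)cc1O[Si](C(C)C)(C(C)C)C(C)C | intermediate
13 | (3S,4R)-3-[4-methoxy-5-(3-methylbut-2-en-1-yl)-2-(triisopropylsilyloxy)phenyl]-7-(triisopropylsilyloxy)-4-(trimethylsilyloxy)chroman | COc1cc(O[Si](C(C)C)(C(C)C)C(C)C)c([C@H]2COc3cc(O[Si](C(C)C)(C(C)C)C(C)C)ccc3[C@@H]2O[Si](C)(C)C)cc1CC=C(C)C | intermediate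
14 | (3S,4R)-3-[4-methoxy-5-(3-methylbut-2-en-1-yl)-2-(triisopropylsilyloxy)phenyl]-7-(triisopropylsilyloxy)chroman-4-ol | COc1cc(O[Si](C(C)C)(C(C)C)C(C)C)c([C@H]2COc3cc(O[Si](C(C)C)(C(C)C)C(C)C)ccc3[C@@H]2O)cc1CC=C(C)C | intermediate
15 | (3S)-3-[4-methoxy-5-(3-methylbut-2-en-1-yl)-2-(triisopropylsilyloxy)phenyl]-7-(triisopropylsilyloxy)chroman-4-one | COc1cc(O[Si](C(C)C)(C(C)C)C(C)C)c([C@H]2COc3cc(O[Si](C(C)C)(C(C)C)C(C)C)ccc3C2=O)cc1CC=C(C)C | intermediate
16 | (3S)-7-hydroxy-3-[2-hydroxy-4-methoxy-5-(3-methylbut-2-en-1-yl)phenyl]chroman-4-one | COc1cc(O)c([C@H]2COc3cc(O)ccc3C2=O)cc1CC=C(C)C | target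

## Step count and least certain steps

Total: 11 steps. Longest linear sequence: 9 steps (5 to 16 through steps 3 to 11). The ring A branch (steps 1 and 2) joins at step 8.

Step 8 (new method, key step). Four things may go wrong:
- The catalyst, helped by the acetic acid that accumulates, may protonate the enol silane at carbon and strip its silyl group, so the nucleophile is consumed before it meets the cation.
- Facial discrimination may be poor, because the stereocentre lies on the nucleophile while the electrophile is a small, loosely held CH2 cation.
- The silyl group may be lost before ring closure, or silanol may be eliminated from the benzylic C4 position of the product under acid, giving a 2H-chromene and erasing C3.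
- The cation may be captured by the prenyl alkene.

The fallback uses known auxiliary chemistry. It sets out from 11 (with 4 as electrophile) and returns at 15.
- Pinnick oxidation of 11 (NaClO2, NaH2PO4, 2-methylbut-2-ene, t-BuOH/H2O) would give [4-methoxy-5-(3-methylbut-2-en-1-yl)-2-(triisopropylsilyloxy)phenyl]acetic acid F1.
- Mixed-anhydride coupling (PivCl, Et3N, LiCl) with commercial (R)-4-benzyloxazolidin-2-one would give (4R)-4-benzyl-3-{[4-methoxy-5-(3-methylbut-2-en-1-yl)-2-(triisopropylsilyloxy)phenyl]acetyl}oxazolidin-2-one F2.
- Its titanium enolate (TiCl4, iPr2NEt, CH2Cl2, 0 °C) would be alkylated by 4, ionised by the same Lewis acid, on the face away from the benzyl group (Evans alkylation with an oxocarbenium precursor). This would give (4R)-4-benzyl-3-{(2S)-2-[4-methoxy-5-(3-methylbut-2-en-1-yl)-2-(triisopropylsilyloxy)phenyl]-3-[3-(triisopropylsilyloxy)phenoxy]propanoyl}oxazolidin-2-one F3.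
- LiOH/H2O2 at 0 °C would remove the auxiliary to give (2S)-2-[4-methoxy-5-(3-methylbut-2-en-1-yl)-2-(triisopropylsilyloxy)phenyl]-3-[3-(triisopropylsilyloxy)phenoxy]propanoic acid F4.
- Oxalyl chloride and then SnCl4 at −78 °C would close ring C by intramolecular Friedel–Crafts acylation para to the ring A silyloxy group, giving 15. Steps 9 and 10 then fall away.

Step 7. Enolisation may give a mixture of double-bond isomers, and the trimethylsilyl enol ether may hydrolyse on handling. Each isomer can lead to a different enantiomer in step 8, so a mixture would erode the enantiomeric purity. The fallback builds the geometry stereospecifically; it sets out from 9 and returns at 12.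
- Colvin homologation of 9 with lithiated trimethylsilyldiazomethane (THF, −78 °C to rt) would give 1-ethynyl-4-methoxy-5-(3-methylbut-2-en-1-yl)-2-(triisopropylsilyloxy)benzene F5.
- Anti-Markovnikov addition of benzoic acid catalysed by Ru(η3-2-methylallyl)2(dppb) would give (Z)-2-[4-methoxy-5-(3-methylbut-2-en-1-yl)-2-(triisopropylsilyloxy)phenyl]ethenyl benzoate F6.
- Cleavage of the ester with two equivalents of MeLi at −78 °C would release the lithium enolate with retention of geometry, and TMSCl would trap it as 12.

Step 5. The prenyl group may transfer through its tertiary terminus (reverse prenylation). Oxidative addition to the electron-rich bromide may also be slow enough for the stannane to add thermally to the aldehyde. The fallback sets out from 7 and returns at 9.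
- Stille coupling with allyltributylstannane (Pd(PPh3)4, PhMe, 100 °C), which has no regiochemical ambiguity, would give 5-allyl-4-methoxy-2-(triisopropylsilyloxy)benzaldehyde F7.
- Cross-metathesis with excess 2-methylbut-2-ene (second-generation Grubbs catalyst, RuCl2(=CHPh)(H2IMes)(PCy3), CH2Cl2, 40 °C) would build the trisubstituted alkene of 9.

Step 11. Once phenoxides appear, fluoride may enolise C3 and racemise the product. The fallback changes the order of events so that no base meets the ketone; it sets out from 14 and returns at 16.
- TBAF/AcOH on 14, where C3 bears no acidic hydrogen, would give (3S,4R)-3-[2-hydroxy-4-methoxy-5-(3-methylbut-2-en-1-yl)phenyl]chroman-4,7-diol F8.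
- Activated MnO2 (EtOAc, rt) would then oxidise only the benzylic C4 alcohol under neutral heterogeneous conditions, giving 16 directly.

## Further compounds

F1 | step 8 | [4-methoxy-5-(3-methylbut-2-en-1-yl)-2-(triisopropylsilyloxy)phenyl]acetic acid | OC(=O)Cc1cc(CC=C(C)C)c(OC)cc1O[Si](C(C)C)(C(C)C)C(C)C
F2 | step 8 | (4R)-4-benzyl-3-{[4-methoxy-5-(3-methylbut-2-en-1-yl)-2-(triisopropylsilyloxy)phenyl]acetyl}oxazolidin-2-one | O=C(Cc1cc(CC=C(C)C)c(OC)cc1O[Si](C(C)C)(C(C)C)C(C)C)N1[C@H](Cc2ccccc2)COC1=O
F3 | step 8 | (4R)-4-benzyl-3-{(2S)-2-[4-methoxy-5-(3-methylbut-2-en-1-yl)-2-(triisopropylsilyloxy)phenyl]-3-[3-(triisopropylsilyloxy)phenoxy]propanoyl}oxazolidin-2-one | O=C(N1[C@H](Cc2ccccc2)COC1=O)[C@H](COc1cccc(O[Si](C(C)C)(C(C)C)C(C)C)c1)c1cc(CC=C(C)C)c(OC)cc1O[Si](C(C)C)(C(C)C)C(C)C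
F4 | step 8 | (2S)-2-[4-methoxy-5-(3-methylbut-2-en-1-yl)-2-(triisopropylsilyloxy)phenyl]-3-[3-(triisopropylsilyloxy)phenoxy]propanoic acid | OC(=O)[C@H](COc1cccc(O[Si](C(C)C)(C(C)C)C(C)C)c1)c1cc(CC=C(C)C)c(OC)cc1O[Si](C(C)C)(C(C)C)C(C)C
F5 | step 7 | 1-ethynyl-4-methoxy-5-(3-methylbut-2-en-1-yl)-2-(triisopropylsilyloxy)benzene | C#Cc1cc(CC=C(C)C)c(OC)cc1O[Si](C(C)C)(C(C)C)C(C)C
F6 | step 7 | (Z)-2-[4-methoxy-5-(3-methylbut-2-en-1-yl)-2-(triisopropylsilyloxy)phenyl]ethenyl benzoate | O=C(O/C=C\c1cc(CC=C(C)C)c(OC)cc1O[Si](C(C)C)(C(C)C)C(C)C)c1ccccc1
F7 | step 5 | 5-allyl-4-methoxy-2-(triisopropylsilyloxy)benzaldehyde | COc1cc(O[Si](C(C)C)(C(C)C)C(C)C)c(C=O)cc1CC=C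
F8 | step 11 | (3S,4R)-3-[2-hydroxy-4-methoxy-5-(3-methylbut-2-en-1-yl)phenyl]chroman-4,7-diol | COc1cc(O)c([C@H]2COc3cc(O)ccc3[C@@H]2O)cc1CC=C(C)C
A1 | alternative 1 | 3-[5-bromo-4-methoxy-2-(methoxymethoxy)phenyl]-3-chloro-3H-diazirine | COCOc1cc(OC)c(Br)cc1C1(Cl)N=N1
A2 | alternative 1 | 6-(methoxymethoxy)-3-(trimethylsilyloxy)benzofuran | COCOc1ccc2c(O[Si](C)(C)C)coc2c1
A3 | alternative 1 | 5'-bromo-4'-methoxy-7,2'-bis(methoxymethoxy)isoflavone | COCOc1ccc2c(c1)occ(-c1cc(Br)c(OC)cc1OCOC)c2=O
A4 | alternative 2 | 2-[2-(2-hydroxy-4-methoxy-5-(3-methylbut-2-en-1-yl)phenyl)-2-(4-methylphenylsulfonyl)ethoxy]-4-(triisopropylsilyloxy)benzaldehyde | O=Cc1ccc(O[Si](C(C)C)(C(C)C)C(C)C)cc1OCC(c1cc(CC=C(C)C)c(OC)cc1O)S(=O)(=O)c1ccc(C)cc1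
A5 | alternative 2 | (3S)-2'-hydroxy-4'-methoxy-5'-(3-methylbut-2-en-1-yl)-7-(triisopropylsilyloxy)isoflavanone | COc1cc(O)c([C@H]2COc3cc(O[Si](C(C)C)(C(C)C)C(C)C)ccc3C2=O)cc1CC=C(C)C
A6 | alternative 3 | 1-[2-hydroxy-4-(methoxymethoxy)phenyl]-2-[4-methoxy-2-(methoxymethoxy)-5-(3-methylbut-2-en-1-yl)phenyl]prop-2-en-1-one | C=C(C(=O)c1ccc(OCOC)cc1O)c1cc(CC=C(C)C)c(OC)cc1OCOC
A7 | alternative 3 | (3S)-4'-methoxy-7,2'-bis(methoxymethoxy)-5'-(3-methylbut-2-en-1-yl)isoflavanone | COc1cc(OCOC)c([C@H]2COc3cc(OCOC)ccc3C2=O)cc1CC=C(C)C
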